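**Retrosynthetic overview**
- Final step is global MOM removal. Before it, the C2–C1′ bond is cut: Rh-catalysed asymmetric 1,4-addition of a B-ring arylboronic acid to an 8-prenyl-5,7-bis(MOM-oxy)chromone, which sets C2 as S.
- The pyranone ring is the only ring built (A and B rings are bought as resorcinol and 4-bromophenol). It is closed on a salicylaldehyde by a proposed Rh-catalysed formyl C–H hydroacylation of ethoxyacetylene with cyclisation.
- The salicylaldehyde comes from 3,5-bis(MOM-oxy)phenol by O-tert-prenylation/Claisen and Mg-mediated ortho-formylation. Both groups go ortho to the one free OH (the future O1), so the 8-prenyl regiochemistry is unambiguous.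
- 3,5-Bis(MOM-oxy)phenol comes from resorcinol by MOM protection and Ir-catalysed C–H borylation/oxidation at C5.
- The boronic acid comes from 4-bromophenol by the same O-tert-prenylation/Claisen, MOM protection and Li–B exchange. One carbonate made from 2-methylbut-3-en-2-ol supplies both prenyl groups.

Assumption: the (S)-biaryl bisphosphine gives the (2S)-flavanone (same sense as (S)-BINAP giving (S)-3-arylcyclohexanones); if the first run shows the opposite sense, the (R)-ligand is used. The one-pot borylation/oxidation is counted as one step.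

Abbreviations: MOM = methoxymethyl; prenyl = 3-methylbut-2-en-1-yl.

**Prenyl donor**

Step 1
Reactants: 1, 2-methylbut-3-en-2-ol
Product: 2, tert-butyl (2-methylbut-3-en-2-yl) carbonate
Conditions: n-BuLi, THF, −78 °C; Boc2O, −78 °C → rt
Reagents that add atoms: di-tert-butyl dicarbonate, CC(C)(C)OC(=O)OC(=O)OC(C)(C)C
Why: O-acylation of the lithium tertiary alkoxide gives the tertiary allylic carbonate that serves as a π-allyl-Pd precursor.

**A-ring / chromone fragment**

Step 2
Reactants: 3, resorcinol
Product: 4, 1,3-bis(methoxymethoxy)benzene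
Conditions: MOMCl (2.5 equiv), i-Pr2NEt, CH2Cl2, 0 °C → rt
Reagents that add atoms: chloromethyl methyl ether, COCCl
Why: Standard phenol O-alkylation (acetal protection) that is stable to base, organometallics and heat in later steps.

Step 3
Reactants: 4, 1,3-bis(methoxymethoxy)benzene
Product: 5, 3,5-bis(methoxymethoxy)phenol
Conditions: [Ir(OMe)(cod)]2 (1 mol %), dtbpy (2 mol %), B2pin2 (0.6 equiv), THF, 80 °C; then 30% H2O2, aq NaOH, 0 °C → rt (one pot)
Reagents that add atoms: hydrogen peroxide, OO (phenol oxygen); bis(pinacolato)diboron, CC1(C)OB(OC1(C)C)B1OC(C)(C)C(C)(C)O1 (boron only in the transient boronate)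
Why: Sterically controlled Ir-catalysed aromatic C–H borylation occurs only at C5 (the one C–H with no ortho substituent), and the C–B bond is oxidised to C–OH by 1,2-migration.

Step 4
Reactants: 5, 3,5-bis(methoxymethoxy)phenol; 2, tert-butyl (2-methylbut-3-en-2-yl) carbonate
Product: 6, 1-[(2-methylbut-3-en-2-yl)oxy]-3,5-bis(methoxymethoxy)benzene
Conditions: 2 (1.5 equiv), Pd(PPh3)4 (2 mol %), THF, 0 °C → rt
Reagents that add atoms: none
Why: Tsuji–Trost O-allylation; under kinetic control the phenoxide (deprotonated by the released tert-butoxide) attacks the more substituted terminus of the 1,1-dimethylallyl-Pd complex to give the tertiary ether.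

Step 5
Reactants: 6, 1-[(2-methylbut-3-en-2-yl)oxy]-3,5-bis(methoxymethoxy)benzene
Product: 7, 3,5-bis(methoxymethoxy)-2-(3-methylbut-2-en-1-yl)phenol
Conditions: PhNEt2, 150 °C
Reagents that add atoms: none
Why: Aromatic Claisen [3,3] rearrangement delivers a linear prenyl group strictly ortho to the oxygen (the two ortho sites are equivalent), followed by rearomatisation.

Step 6
Reactants: 7, 3,5-bis(methoxymethoxy)-2-(3-methylbut-2-en-1-yl)phenol
Product: 8, 2-hydroxy-4,6-bis(methoxymethoxy)-3-(3-methylbut-2-en-1-yl)benzaldehyde
Conditions: MgCl2, Et3N, (CH2O)n, MeCN, 80 °C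
Reagents that add atoms: paraformaldehyde (formaldehyde), C=O
Why: Casnati–Skattebøl ortho-formylation; the magnesium phenoxide delivers formaldehyde only to the single free position ortho to OH, and the buffered medium spares the MOM and prenyl groups.

Step 7
Reactants: 8, 2-hydroxy-4,6-bis(methoxymethoxy)-3-(3-methylbut-2-en-1-yl)benzaldehyde; 9, ethoxyacetylene
Product: 10, 5,7-bis(methoxymethoxy)-8-(3-methylbut-2-en-1-yl)-4H-chromen-4-one
Conditions: [Rh(cod)Cl]2 (2.5 mol %), dppf (5 mol %), Na2CO3 (0.2 equiv), 9 (3 equiv, slow addition), toluene, 60 °C; then DBU (cat.), 60 °C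
Reagents that add atoms: none
Why: Proposed new method: phenoxide-chelated oxidative addition of Rh(I) into the formyl C–H gives an acyl(hydrido)Rh(III) chelate; hydride inserts at the oxygen-bearing (electrophilic) carbon of the polarised ynol ether, placing Rh on the unhindered CH terminus, and acyl–alkenyl reductive elimination gives ArCO–CH=CH–OEt, which the ortho-phenoxide closes 6-endo with loss of ethanol to form the 2,3-unsubstituted chromone redox-neutrally; the closest known reactions are Rh/dppf salicylaldehyde–alkyne hydroacylation (including tandem hydroacylation/oxa-Michael to chromanones) and the closure of β-alkoxy or β-amino enones to chromones, but an ynol ether partner has not been shown.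

**B-ring fragment**

Step 8
Reactants: 11, 4-bromophenol; 2, tert-butyl (2-methylbut-3-en-2-yl) carbonate
Product: 12, 1-bromo-4-[(2-methylbut-3-en-2-yl)oxy]benzene
Conditions: 2 (1.5 equiv), Pd(PPh3)4 (2 mol %), THF, 0 °C → rt
Reagents that add atoms: none
Why: Tsuji–Trost O-tert-prenylation as in step 4; π-allyl formation is much faster than Ar–Br oxidative addition at this temperature.

Step 9
Reactants: 12, 1-bromo-4-[(2-methylbut-3-en-2-yl)oxy]benzene
Product: 13, 4-bromo-2-(3-methylbut-2-en-1-yl)phenol
Conditions: PhNEt2, 160 °C
Reagents that add atoms: none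
Why: Aromatic Claisen rearrangement places the linear prenyl group ortho to OH (the para position is blocked by Br).

Step 10
Reactants: 13, 4-bromo-2-(3-methylbut-2-en-1-yl)phenol
Product: 14, 4-bromo-1-(methoxymethoxy)-2-(3-methylbut-2-en-1-yl)benzene
Conditions: MOMCl, i-Pr2NEt, CH2Cl2, 0 °C → rt
Reagents that add atoms: chloromethyl methyl ether, COCCl
Why: Phenol protection prevents quenching of the aryllithium and of the later aryl-rhodium species.

Step 11
Reactants: 14, 4-bromo-1-(methoxymethoxy)-2-(3-methylbut-2-en-1-yl)benzene
Product: 15, [4-(methoxymethoxy)-3-(3-methylbut-2-en-1-yl)phenyl]boronic acid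
Conditions: n-BuLi, THF, −78 °C; B(Oi-Pr)3, −78 °C → rt; aq NH4Cl
Reagents that add atoms: triisopropyl borate, CC(C)OB(OC(C)C)OC(C)C; water, O
Why: Br–Li exchange is faster than MOM-directed ortho-lithiation at −78 °C, and borate trapping with mild hydrolysis gives the boronic acid with the MOM group intact.

**Fragment union and end game**

Step 12
Reactants: 10, 5,7-bis(methoxymethoxy)-8-(3-methylbut-2-en-1-yl)-4H-chromen-4-one; 15, [4-(methoxymethoxy)-3-(3-methylbut-2-en-1-yl)phenyl]boronic acid
Product: 16, (2S)-5,7-bis(methoxymethoxy)-2-[4-(methoxymethoxy)-3-(3-methylbut-2-en-1-yl)phenyl]-8-(3-methylbut-2-en-1-yl)chroman-4-one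
Conditions: [Rh(OH)(cod)]2 (1.5 mol %), (S)-MeO-F12-BIPHEP [6,6′-dimethoxybiphenyl-2,2′-diylbis(bis(3,4,5-trifluorophenyl)phosphine)] (3.3 mol %), 15 (2.5 equiv), toluene–H2O (10:1), 40 °C
Reagents that add atoms: none
Why: Hayashi–Miyaura Rh-catalysed asymmetric 1,4-addition: B-to-Rh transmetalation, then enantioface-selective insertion of the chromone C2=C3 into Ar–Rh(P–P*) and protonolysis of the oxa-π-allyl rhodium forms C2–C1′ and sets C2 as S under ligand control; the electron-poor bisphosphine speeds addition to the electron-rich chromone at low temperature without strong base, so the flavanone does not ring-open.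

Step 13
Reactants: 16, the tris-MOM (2S)-flavanone
Product: 17, euchrestaflavanone A, (2S)-5,7-dihydroxy-2-[4-hydroxy-3-(3-methylbut-2-en-1-yl)phenyl]-8-(3-methylbut-2-en-1-yl)chroman-4-one
Conditions: 3 M aq HCl, MeOH, 45 °C (stop at full conversion)
Reagents that add atoms: none
Why: Acid-catalysed acetal hydrolysis removes all three MOM groups; mild temperature and short time avoid prenyl–phenol cyclisation and leave the C2 stereocentre untouched (no base, so no retro-oxa-Michael).

**Compound list**
1 | 2-methylbut-3-en-2-ol | C=CC(C)(C)O | starting material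
2 | tert-butyl (2-methylbut-3-en-2-yl) carbonate | C=CC(C)(C)OC(=O)OC(C)(C)C | intermediate
3 | resorcinol | Oc1cccc(O)c1 | starting material
4 | 1,3-bis(methoxymethoxy)benzene | COCOc1cccc(OCOC)c1 | intermediate
5 | 3,5-bis(methoxymethoxy)phenol | COCOc1cc(O)cc(OCOC)c1 | intermediate
6 | 1-[(2-methylbut-3-en-2-yl)oxy]-3,5-bis(methoxymethoxy)benzene | C=CC(C)(C)Oc1cc(OCOC)cc(OCOC)c1 | intermediate
7 | 3,5-bis(methoxymethoxy)-2-(3-methylbut-2-en-1-yl)phenol | CC(C)=CCc1c(O)cc(OCOC)cc1OCOC | intermediate
8 | 2-hydroxy-4,6-bis(methoxymethoxy)-3-(3-methylbut-2-en-1-yl)benzaldehyde | CC(C)=CCc1c(O)c(C=O)c(OCOC)cc1OCOC | intermediate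
9 | ethoxyacetylene | C#COCC | starting material
10 | 5,7-bis(methoxymethoxy)-8-(3-methylbut-2-en-1-yl)-4H-chromen-4-one | O=c1ccoc2c(CC=C(C)C)c(OCOC)cc(OCOC)c12 | intermediate
11 | 4-bromophenol | Oc1ccc(Br)cc1 | starting material
12 | 1-bromo-4-[(2-methylbut-3-en-2-yl)oxy]benzene | C=CC(C)(C)Oc1ccc(Br)cc1 | intermediate
13 | 4-bromo-2-(3-methylbut-2-en-1-yl)phenol | CC(C)=CCc1cc(Br)ccc1O | intermediate
14 | 4-bromo-1-(methoxymethoxy)-2-(3-methylbut-2-en-1-yl)benzene | CC(C)=CCc1cc(Br)ccc1OCOC | intermediate
15 | [4-(methoxymethoxy)-3-(3-methylbut-2-en-1-yl)phenyl]boronic acid | CC(C)=CCc1cc(B(O)O)ccc1OCOC | intermediate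
16 | (2S)-5,7-bis(methoxymethoxy)-2-[4-(methoxymethoxy)-3-(3-methylbut-2-en-1-yl)phenyl]-8-(3-methylbut-2-en-1-yl)chroman-4-one | CC(C)=CCc1cc([C@@H]2CC(=O)c3c(OCOC)cc(OCOC)c(CC=C(C)C)c3O2)ccc1OCOC | intermediate
17 | euchrestaflavanone A | CC(C)=CCc1cc([C@@H]2CC(=O)c3c(O)cc(O)c(CC=C(C)C)c3O2)ccc1O | target

**Step count**
- Total steps: 13.
- Longest linear sequence: 8 (steps 2, 3, 4, 5, 6, 7, 12, 13 from resorcinol), i.e. 8/13 of the total.

**Three steps most likely to fail**
1. Step 7 (proposed hydroacylation/annulation). Risks are wrong-way insertion, ethoxyacetylene oligomerisation or addition to the phenol, and slow C–H activation of the hindered aldehyde. Fallback with known chemistry: add ethynylmagnesium bromide (excess, THF, 0 °C) to 8, oxidise the propargylic alcohol with MnO2 to the o-hydroxyaryl ynone, and close it 6-endo with catalytic Et2NH in EtOH to give 10. This adds one step (14 total, longest sequence 9).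
2. Step 12 (asymmetric 1,4-addition to an electron-rich 5,7,8-substituted chromone). Risks are low conversion, protodeboronation of 15, and loss of ee by ring opening. Fallback: a chalcone route. Convert 8 to the methyl ketone (MeMgBr, then MnO2), condense it with 4-(methoxymethoxy)-3-prenylbenzaldehyde (from 14 by n-BuLi/DMF), then cyclise by oxa-Michael addition with a bifunctional cinchona–thiourea catalyst, or cyclise racemically (NaOAc, EtOH) and separate the (S)-enantiomer by preparative chiral chromatography.
3. Step 13 (global MOM removal). Risks are acid-induced cyclisation of the prenyl groups onto the neighbouring phenols (dimethylchromans) or partial racemisation. Fallback: change the protecting-group strategy to silyl ethers (TBS in place of MOM in steps 2 and 10) and finish with buffered fluoride (HF·pyridine or TBAF/AcOH, 0 °C), which avoids strong acid altogether.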